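**Strategy.** Each ring of the symmetric 2,2'-biquinone is cut into a four-carbon unit, C(=O)–C(OH)=C(CH3)–C(=O), taken from diisopropyl squarate, and a two-carbon unit, C(biaryl)=C(CH2CH2Ph), taken from 4-phenyl-1-butyne. The key step is a Moore rearrangement of a 4-alkynyl-4-(tributylstannyloxy)cyclobutenone. Electrocyclic opening gives an enynylketene, and the quinone ring closes by bonding the ketene carbon (the carbonyl flanked by C–O) to the phenethyl-bearing alkyne carbon, while tin shifts from oxygen to the neighbouring ring carbon. That carbon is the biaryl carbon, so copper-mediated homocoupling of the stannylquinone and cleavage of two isopropyl ethers finish the target.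

Key step: step 3

Assumption: the target SMILES defines no stereo element, so the hindered biaryl axis is left unassigned; the single carbinol stereocentre of compounds 4 to 10 is racemic and is destroyed in step 3.

**Step 1**
Reactants: 1 3,4-di(propan-2-yloxy)cyclobut-3-ene-1,2-dione (diisopropyl squarate); 2 but-3-yn-1-ylbenzene (4-phenyl-1-butyne)
Product: 5 4-(4-phenylbut-1-yn-1-yl)-2,3-di(propan-2-yloxy)-4-(trimethylsilyloxy)cyclobut-2-en-1-one (racemic), via lithium acetylide 3 (not isolated), via lithium alkoxide 4 (not isolated)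
Conditions: 2, nBuLi, THF, −78 °C; add to 1, THF, −78 °C; TMSCl, −78 °C to rt
Reagents that add atoms: chlorotrimethylsilane, C[Si](C)(C)Cl
Why: Acetylide 1,2-addition to one of the two equivalent squarate carbonyls at low temperature is the standard entry to 4-alkynyl-4-hydroxycyclobutenones, and the tertiary lithium alkoxide is silylated in the same flask; the new stereocentre forms racemic and is removed later.

**Step 2**
Reactants: 5 4-(4-phenylbut-1-yn-1-yl)-2,3-di(propan-2-yloxy)-4-(trimethylsilyloxy)cyclobut-2-en-1-one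
Product: 9 4-hydroxy-3-methyl-4-(4-phenylbut-1-yn-1-yl)-2-(propan-2-yloxy)cyclobut-2-en-1-one (racemic), via lithium alkoxide 6 (not isolated), via trifluoroacetate 7 (not isolated), via silyl ether 8 (not isolated)
Conditions: MeLi, THF, −78 °C; TFAA, −78 °C; H2O; then 1 M aq HCl, THF, 0 °C to rt
Reagents that add atoms: methyllithium, C[Li]; water, O
Why: MeLi adds 1,2 to the remaining ring carbonyl, TFAA turns the new alkoxide into a leaving group whose ionisation is assisted by the distal isopropoxy group, and hydrolysis of the resulting oxocarbenium ion (1,3-carbonyl transposition, the squarate-to-cyclobutenone protocol) places the carbonyl between the carbinol carbon and the isopropoxy carbon with methyl on the β-carbon; dilute HCl then cleaves the tertiary trimethylsilyl ether.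

**Step 3**
Reactants: 9 4-hydroxy-3-methyl-4-(4-phenylbut-1-yn-1-yl)-2-(propan-2-yloxy)cyclobut-2-en-1-one
Product: 13 3-methyl-6-(2-phenylethyl)-2-(propan-2-yloxy)-5-(tributylstannyl)cyclohexa-2,5-diene-1,4-dione, via stannyl ether 10 (not isolated), via enynylketene 11 (not isolated), via diradical 12 (not isolated)
Conditions: Bu3SnOMe (1.1 equiv), PhMe, rt, MeOH removed in vacuo; then degassed PhMe, 110 °C
Reagents that add atoms: tributyltin methoxide, CCCC[Sn](CCCC)(CCCC)OC
Why: Stannyl ether 10 forms by alkoxide exchange, and on heating the cyclobutenone opens by 4π-conrotatory electrocyclic cleavage of its C1–C4 bond, the stannyloxy donor rotating outward so that the alkynyl group lies cis to the ketene in 11. The ketene carbon, flanked by the isopropoxy-bearing carbon, then bonds to the distal, phenethyl-bearing alkyne carbon, closing the six-membered ring in a 6-endo-dig sense to the aryl σ/phenoxyl diradical 12, and a 1,3-shift of tin from oxygen to the adjacent radical carbon delivers the para-quinone. The closest known reaction is the Moore rearrangement of 4-alkynyl-4-(trialkylstannyloxy)cyclobutenones to stannylquinones. No stereocentre is formed and the racemic carbinol centre is destroyed. The step needs six- over five-membered closure, which the alkyl-substituted (not radical-stabilising) alkyne secures, and tin transfer over hydrogen transfer, which the absence of an O–H bond and of a hydrogen-donor solvent secures.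

**Step 4**
Reactants: 13 3-methyl-6-(2-phenylethyl)-2-(propan-2-yloxy)-5-(tributylstannyl)cyclohexa-2,5-diene-1,4-dione (two molecules)
Product: 14 5,5'-dimethyl-2,2'-bis(2-phenylethyl)-4,4'-di(propan-2-yloxy)-[1,1'-bi(cyclohexa-1,4-diene)]-3,3',6,6'-tetrone
Conditions: CuCl (2.5 equiv), degassed DMF, rt to 60 °C
Reagents that add atoms: none
Why: Tin-to-copper transmetalation should give a quinonylcopper species of monovalent copper that couples with a second one with deposition of copper metal (CuCl-mediated oxidative homocoupling of alkenylstannanes carrying a conjugated carbonyl), so the biaryl bond forms only at the two tin-bearing carbons.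

**Step 5**
Reactants: 14 5,5'-dimethyl-2,2'-bis(2-phenylethyl)-4,4'-di(propan-2-yloxy)-[1,1'-bi(cyclohexa-1,4-diene)]-3,3',6,6'-tetrone
Product: 15 4,4'-dihydroxy-5,5'-dimethyl-2,2'-bis(2-phenylethyl)-[1,1'-bi(cyclohexa-1,4-diene)]-3,3',6,6'-tetrone (target)
Conditions: BCl3 (excess), CH2Cl2, −78 to 0 °C; aq work-up
Reagents that add atoms: none
Why: BCl3 chelates the vinylogous ester oxygen and the neighbouring carbonyl, chloride removes the secondary isopropyl group (Lewis acid dealkylation of isopropyl ethers), and hydrolysis of the borate should release the 2-hydroxy-1,4-quinone, the only para-quinone tautomer of this trioxygenated ring.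

**Compound list**
1 | 3,4-di(propan-2-yloxy)cyclobut-3-ene-1,2-dione (diisopropyl squarate) | CC(C)OC1=C(OC(C)C)C(=O)C1=O | starting material
2 | but-3-yn-1-ylbenzene (4-phenyl-1-butyne) | C#CCCc1ccccc1 | starting material
3 | lithium 4-phenylbut-1-yn-1-ide | [Li]C#CCCc1ccccc1 | intermediate
4 | lithium 4-oxo-1-(4-phenylbut-1-yn-1-yl)-2,3-di(propan-2-yloxy)cyclobut-2-en-1-olate (racemic) | [Li]OC1(C#CCCc2ccccc2)C(OC(C)C)=C(OC(C)C)C1=O | intermediate
5 | 4-(4-phenylbut-1-yn-1-yl)-2,3-di(propan-2-yloxy)-4-(trimethylsilyloxy)cyclobut-2-en-1-one (racemic) | C[Si](C)(C)OC1(C#CCCc2ccccc2)C(OC(C)C)=C(OC(C)C)C1=O | intermediate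
6 | lithium 1-methyl-4-(4-phenylbut-1-yn-1-yl)-2,3-di(propan-2-yloxy)-4-(trimethylsilyloxy)cyclobut-2-en-1-olate (diastereomer mixture) | [Li]OC1(C)C(OC(C)C)=C(OC(C)C)C1(O[Si](C)(C)C)C#CCCc1ccccc1 | intermediate
7 | 1-methyl-4-(4-phenylbut-1-yn-1-yl)-2,3-di(propan-2-yloxy)-4-(trimethylsilyloxy)cyclobut-2-en-1-yl trifluoroacetate | CC1(OC(=O)C(F)(F)F)C(OC(C)C)=C(OC(C)C)C1(O[Si](C)(C)C)C#CCCc1ccccc1 | intermediate
8 | 3-methyl-4-(4-phenylbut-1-yn-1-yl)-2-(propan-2-yloxy)-4-(trimethylsilyloxy)cyclobut-2-en-1-one (racemic) | CC1=C(OC(C)C)C(=O)C1(O[Si](C)(C)C)C#CCCc1ccccc1 | intermediate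
9 | 4-hydroxy-3-methyl-4-(4-phenylbut-1-yn-1-yl)-2-(propan-2-yloxy)cyclobut-2-en-1-one (racemic) | CC1=C(OC(C)C)C(=O)C1(O)C#CCCc1ccccc1 | intermediate
10 | 3-methyl-4-(4-phenylbut-1-yn-1-yl)-2-(propan-2-yloxy)-4-(tributylstannyloxy)cyclobut-2-en-1-one (racemic) | CC1=C(OC(C)C)C(=O)C1(O[Sn](CCCC)(CCCC)CCCC)C#CCCc1ccccc1 | intermediate
11 | (3E)-3-methyl-8-phenyl-2-(propan-2-yloxy)-4-(tributylstannyloxy)octa-1,3-dien-5-yn-1-one (enynylketene) | O=C=C(OC(C)C)/C(C)=C(O[Sn](CCCC)(CCCC)CCCC)\C#CCCc1ccccc1 | intermediate
12 | 3-methyl-6-(2-phenylethyl)-2-(propan-2-yloxy)-4-(tributylstannyloxy)phenoxyl with a σ-radical at ring carbon 5 (diradical) | CC(C)Oc1c([O])c(CCc2ccccc2)[c]c(O[Sn](CCCC)(CCCC)CCCC)c1C | intermediate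
13 | 3-methyl-6-(2-phenylethyl)-2-(propan-2-yloxy)-5-(tributylstannyl)cyclohexa-2,5-diene-1,4-dione | CC(C)OC1=C(C)C(=O)C([Sn](CCCC)(CCCC)CCCC)=C(CCc2ccccc2)C1=O | intermediate
14 | 5,5'-dimethyl-2,2'-bis(2-phenylethyl)-4,4'-di(propan-2-yloxy)-[1,1'-bi(cyclohexa-1,4-diene)]-3,3',6,6'-tetrone | CC(C)OC1=C(C)C(=O)C(C2=C(CCc3ccccc3)C(=O)C(OC(C)C)=C(C)C2=O)=C(CCc2ccccc2)C1=O | intermediate
15 | 4,4'-dihydroxy-5,5'-dimethyl-2,2'-bis(2-phenylethyl)-[1,1'-bi(cyclohexa-1,4-diene)]-3,3',6,6'-tetrone | CC1=C(O)C(=O)C(CCc2ccccc2)=C(C2=C(CCc3ccccc3)C(=O)C(O)=C(C)C2=O)C1=O | target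

**Step count.** Total: 5 steps. Longest linear sequence: 5 steps (1 and 2 to 15).

**Steps most likely to fail**

Step 3. Tin transfer may lose out to hydrolysis of the O–Sn bond by adventitious water and to hydrogen transfer, and the ketene may close to a five-membered ring instead. The fallback sets out from 9 and comes back at 14. Heating 9 itself in PhMe at 110 °C should give, by the classical Moore rearrangement with transfer of the hydroxyl hydrogen, 3-methyl-6-(2-phenylethyl)-2-(propan-2-yloxy)cyclohexa-2,5-diene-1,4-dione F1. Addition of Br2 to its only hydrogen-bearing ring double bond (CH2Cl2, 0 °C) and elimination with Et3N should give 5-bromo-3-methyl-6-(2-phenylethyl)-2-(propan-2-yloxy)cyclohexa-2,5-diene-1,4-dione F2. Reductive Ullmann-type homocoupling of F2 with CuTC (Cu(O2CC4H3S), copper thiophene-2-carboxylate of monovalent copper) in NMP at rt, assisted by the carbonyl ortho to bromine, should give 14.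

Step 4. Transmetalation and coupling at a carbon flanked by a carbonyl and a phenethyl group may be slow, so that protodestannylation competes with formation of the crowded biaryl bond. The fallback sets out from 13 and comes back at 14. Half of 13 is treated with I2 (CH2Cl2, 0 °C) to give 5-iodo-3-methyl-6-(2-phenylethyl)-2-(propan-2-yloxy)cyclohexa-2,5-diene-1,4-dione F3. Stille cross-coupling of F3 with the remaining 13 (Pd2(dba)3, AsPh3, CuI, DMF, 50 °C) would then form the same bond through oxidative addition to zerovalent palladium rather than through oxidative homocoupling.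

Step 2. Ionisation may occur at the propargylic carbinol carbon once the silyl group is lost early, or the strained ring may open under the acidic conditions, eroding the regiochemistry of the carbonyl transposition. The fallback sets out from 1 and comes back at 9.
- MeLi addition to 1 (THF, −78 °C) and hydrolysis with aq HCl should give 3-methyl-4-(propan-2-yloxy)cyclobut-3-ene-1,2-dione F4.
- Ketalisation of its more electrophilic carbonyl, the one next to the isopropoxy carbon, with 1,2-bis(trimethylsilyloxy)ethane and catalytic TMSOTf (CH2Cl2, −78 °C) should give 7-methyl-8-(propan-2-yloxy)-1,4-dioxaspiro[4.3]oct-7-en-6-one F5.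
- Acetylide 3 is then forced onto the remaining carbonyl, giving 6-hydroxy-7-methyl-6-(4-phenylbut-1-yn-1-yl)-8-(propan-2-yloxy)-1,4-dioxaspiro[4.3]oct-7-ene F6.
- Mild aqueous acid (dilute H2SO4, THF, rt) should remove the dioxolane and give 9.

**Further compounds**
F1 | step 3 | 3-methyl-6-(2-phenylethyl)-2-(propan-2-yloxy)cyclohexa-2,5-diene-1,4-dione | CC(C)OC1=C(C)C(=O)C=C(CCc2ccccc2)C1=O
F2 | step 3 | 5-bromo-3-methyl-6-(2-phenylethyl)-2-(propan-2-yloxy)cyclohexa-2,5-diene-1,4-dione | CC(C)OC1=C(C)C(=O)C(Br)=C(CCc2ccccc2)C1=O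
F3 | step 4 | 5-iodo-3-methyl-6-(2-phenylethyl)-2-(propan-2-yloxy)cyclohexa-2,5-diene-1,4-dione | CC(C)OC1=C(C)C(=O)C(I)=C(CCc2ccccc2)C1=O
F4 | step 2 | 3-methyl-4-(propan-2-yloxy)cyclobut-3-ene-1,2-dione | CC1=C(OC(C)C)C(=O)C1=O
F5 | step 2 | 7-methyl-8-(propan-2-yloxy)-1,4-dioxaspiro[4.3]oct-7-en-6-one | CC1=C(OC(C)C)C2(OCCO2)C1=O
F6 | step 2 | 6-hydroxy-7-methyl-6-(4-phenylbut-1-yn-1-yl)-8-(propan-2-yloxy)-1,4-dioxaspiro[4.3]oct-7-ene (racemic) | CC1=C(OC(C)C)C2(OCCO2)C1(O)C#CCCc1ccccc1
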